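The data are calculated with made-up constants.

The pitfall with these runs was to read them by the clock, for elm had more enzyme than cedar, so its minutes were not cedar's.

| setting | cedar | elm | maple | flask |
|---|---|---|---|---|
| substrate | 10 mM (in portions, 3) | 10 mM (in portions, 3) | 5 mM (in portions, 3) | 10 mM (in portions, 3) |
| enzyme | 0.80 µM | 1.8 µM | 1.2 µM | 1.2 µM |
| remark | run made earlier; portions every 2.5 s | run made earlier; portions every 2.5 s | run made earlier; portions every 2.5 s | the portions of substrate follow each other after 2.5 s, the first at the start |
| time |  |  |  | 4.0 min |

- cedar (time / min: substrate / %, product / %): 0.333: 95.7, 4.2; 0.667: 92.0, 8.5; 1.00: 87.6, 12.4; 1.33: 83.1, 16.9; 1.50: 81.5, 18.5; 2.00: 75.7, 24.3; 2.50: 70.4, 29.8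
- elm (time / min: substrate / %, product / %): 0.200: 95.2, 5.4; 0.333: 91.4, 9.0; 0.417: 89.0, 11.1; 0.667: 82.0, 18.1; 1.00: 73.5, 26.5; 1.50: 62.3, 38.2; 2.50: 43.3, 56.7
- maple (time / min: substrate / %, product / %): 0.200: 96.6, 3.9; 0.333: 93.1, 6.8; 0.667: 85.9, 13.8; 1.33: 72.9, 27.7; 2.50: 53.9, 46.5

(standard deviation of a reading: 0.3 percentage points)

- the numbers in the tables scatter with a standard deviation of 0.3 percentage points
- candidate steps: substrate + enzyme <-> complex; complex -> enzyme + product
- the reaction counts as stopped when no species that holds the substrate changes by six tenths of a point or more over the second half of the time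

- why nothing more happens at 4.0 min, or that something still does (no working catalyst is left / forward and back rates have come level / it is still moving / all of the substrate has reacted)
- share of the substrate used up at 4.0 min
- product at 4.0 min, in percent of the substrate charged
- amount of product if the flask were left three thousand times as long, in percent of the substrate charged

So I multiplied enzyme by time and called that the enzyme dose, the axis of Selwyn's test; the flask reached 4.80 µM·min. Cedar at 1.50 min and elm at 0.667 min had the same dose, 1.20 µM·min. They gave 18.5% and 18.1% product, 0.4 percentage points apart, with readings scattering by 0.3 points. So I saw no enzyme lost, and at this charge the dose could stand in for time.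

But the portions had to be checked. The last came at 5.00 s, far less than 4.0 min, so I ignored them. The flask's enzyme was 0.0120% of its substrate charge, less than the scatter, so I read substrate used up as product.

Elm passed 2.70 µM·min at 38.2% and 4.50 µM·min at 56.7%. Carrying that step on to the flask's dose gave me 59.8%. Half the flask's dose, 2.40 µM·min, lay below 2.70 µM·min, so by this estimate its second half added more than 22 points, and I called it still moving. The candidate steps hold no way back from product, so I expected 100% product in the end.

The forecast said it is still moving, with 58.6% used up (56.5% to 60.5%), 58.6% product and 100% in the end, adding “The product step is irreversible”; my figure lay 1.2 points above its 58.6%.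

The flask's answer was: it is still moving, with 59.4% used up, 59.4% product and 100% in the end.

    substrate + enzyme ⇌ complex (K = 47.0 M⁻¹, k = 8.20 × 10⁶ M⁻¹ s⁻¹)
    complex → enzyme + product (k = 88.0 s⁻¹)

The flask's 59.4% at 4.80 µM·min stood 2.7 points above elm's reading at 4.50 µM·min. The same flask read at 2.5 min had a dose of 3.00 µM·min, which lay 0.300 µM·min past elm's 2.70 µM·min. Elm's step put its product at 41.3%. At that time the flask held 58.4% substrate and 41.6% product.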